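**Retrosynthetic overview**

1. The target is luteolin carrying a [(1S,2S)-2-hydroxy-2,6,6-trimethylcyclohexyl]methyl group at C6 of ring A. The three flavone rings are bought intact as luteolin, and the last C–C disconnection is the aryl C6–CH2 bond (Negishi coupling of a primary alkylzinc with a 6-iodo-tetra-O-benzylluteolin).
2. The zinc-bearing CH2 is the α-carbon of a CH2CO2Me arm on the cyclohexane; the ester carbon is excised as CO2 by saponification and iododecarboxylation.
3. The strategy rests on the cyclohexane C1–C2 bond, which joins the CH that carries the benzylic CH2 (C1) to the methyl carbinol carbon (C2); these are the only two stereocentres. A samarium ketyl at C2 adding to an enoate β-carbon at C1 makes this bond, closes the cyclohexane (the only ring formed in the route) and sets both centres in one step.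
4. The acyclic keto enoate is assembled from isobutyronitrile (the gem-dimethyl carbon), an iodo ketal (tether and masked methyl ketone) and trimethyl phosphonoacetate (the enoate).

Key step: step 6

Assumption: the sense of induction of the samarium–aminodiol complex cannot be predicted with confidence, so the ligand antipode that delivers the (1S,2S) series is the one taken; each antipode is made in one operation from benzylamine and one enantiomer of styrene oxide, and the ligand is treated as a recoverable reagent, not as a step.

**Step 1**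
Reactants: 1 2-(3-chloropropyl)-2-methyl-1,3-dioxolane
Product: 2 2-(3-iodopropyl)-2-methyl-1,3-dioxolane
Conditions: NaI, NaHCO3 (cat.), acetone, reflux
Reagents that add atoms: sodium iodide, [Na+].[I-]
Why: Finkelstein halide exchange (SN2) at the primary chloride is driven by precipitation of NaCl from acetone, and the dioxolane is inert under these neutral conditions.

**Step 2**
Reactants: 3 isobutyronitrile; 2 2-(3-iodopropyl)-2-methyl-1,3-dioxolane
Product: 5 2,2-dimethyl-5-(2-methyl-1,3-dioxolan-2-yl)pentanenitrile, via lithiated isobutyronitrile 4 (not isolated)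
Conditions: LiN(iPr)2, THF, −78 °C; then 2, −78 °C → rt
Reagents that add atoms: none
Why: α-Alkylation of a lithiated nitrile, in which the small and strongly nucleophilic tertiary nitrile anion should displace the unhindered primary iodide and create the quaternary CMe2 carbon while the ketal keeps the ketone away from the base.

**Step 3**
Reactants: 5 2,2-dimethyl-5-(2-methyl-1,3-dioxolan-2-yl)pentanenitrile
Product: 7 2,2-dimethyl-5-(2-methyl-1,3-dioxolan-2-yl)pentanal, via aluminium aldiminate 6 (not isolated)
Conditions: iBu2AlH, CH2Cl2, −78 °C; then aq. citric acid (pH 4), 0 °C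
Reagents that add atoms: water, O
Why: Partial reduction of a nitrile by iBu2AlH stops at the N-aluminio aldimine, which mild aqueous acid hydrolyses to the non-enolisable aldehyde under conditions (pH 4, 0 °C, short contact) that the dioxolane should survive.

**Step 4**
Reactants: 7 2,2-dimethyl-5-(2-methyl-1,3-dioxolan-2-yl)pentanal; 8 trimethyl phosphonoacetate
Product: 10 methyl (E)-4,4-dimethyl-7-(2-methyl-1,3-dioxolan-2-yl)hept-2-enoate, via sodium phosphonate anion 9 (not isolated)
Conditions: NaH, THF, 0 °C; then 7, 0 °C → rt
Reagents that add atoms: none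
Why: Horner–Wadsworth–Emmons olefination of an aldehyde without α-hydrogens by a stabilised phosphonate anion should give the (E)-enoate, the quaternary neighbour reinforcing the usual E preference.

**Step 5**
Reactants: 10 methyl (E)-4,4-dimethyl-7-(2-methyl-1,3-dioxolan-2-yl)hept-2-enoate
Product: 11 methyl (E)-4,4-dimethyl-8-oxonon-2-enoate
Conditions: 1 M aq. HCl, THF, rt
Reagents that add atoms: water, O
Why: Acid-catalysed acetal hydrolysis frees the methyl ketone, and the enoate is inert to dilute acid at room temperature.

**Step 6**
Reactants: 11 methyl (E)-4,4-dimethyl-8-oxonon-2-enoate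
Product: 12 methyl 2-[(1S,2S)-2-hydroxy-2,6,6-trimethylcyclohexyl]acetate
Conditions: SmI2 (2.5 equiv), 2,2'-(benzylazanediyl)bis(1-phenylethan-1-ol) (single enantiomer, 2.5 equiv), t-BuOH (2.5 equiv), THF, −78 → −30 °C, slow addition of 11
Reagents that add atoms: none
Why: Proposed new method: the ligated SmI2 transfers one electron to the methyl ketone to give a samarium ketyl, whose carbon (C8 of the chain, C2 of the new ring) adds to the enoate β-carbon (C3 of the chain, C1 of the ring), and a second electron turns the resulting α-ester radical into a samarium enolate that t-BuOH protonates, so the net change is the C1–C2 bond plus two hydrogens. The closest known reaction type is the SmI2 ketyl–olefin (ketone–enoate) cyclisation, established as a diastereoselective but racemic process; the new element is a samarium-bound chiral aminodiol choosing between the two enantiomeric transition states. The cyclohexane closes 6-exo-trig through a chair-like transition state with the (E)-enoate pseudo-equatorial. The configuration at C2 relative to C1 is set by the ketyl oxygen, which carries the bulky ligated trivalent samarium and negative charge and therefore lies anti to the enoate and its developing enolate, placing hydroxyl trans and methyl cis to the CH2CO2Me arm; the absolute configuration at both centres is set by the enoate face that the chiral samarium ketyl attacks, and HMPA is left out because it would displace the ligand. The step needs trans over cis closure and cyclisation over pinacol coupling or simple ketone reduction: the gem-dimethyl group in the tether (Thorpe–Ingold effect) and the conjugated acceptor favour ring closure, and any cis isomer should close to the cis-fused γ-lactone and be removed by chromatography.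

**Step 7**
Reactants: 12 methyl 2-[(1S,2S)-2-hydroxy-2,6,6-trimethylcyclohexyl]acetate
Product: 13 methyl 2-[(1S,2S)-2,6,6-trimethyl-2-(triethylsilyloxy)cyclohexyl]acetate
Conditions: Et3SiOTf, 2,6-lutidine, CH2Cl2, −78 → 0 °C
Reagents that add atoms: triethylsilyl trifluoromethanesulfonate, CC[Si](CC)(CC)OS(=O)(=O)C(F)(F)F
Why: Silylation of the hindered tertiary alcohol by a silyl triflate with a non-nucleophilic base should outrun lactonisation at low temperature, and the ether blocks lactone formation and alkoxy-radical fragmentation in the following steps.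

**Step 8**
Reactants: 13 methyl 2-[(1S,2S)-2,6,6-trimethyl-2-(triethylsilyloxy)cyclohexyl]acetate
Product: 15 2-[(1S,2S)-2,6,6-trimethyl-2-(triethylsilyloxy)cyclohexyl]acetic acid, via lithium carboxylate 14 (not isolated)
Conditions: LiOH, THF/MeOH/H2O, 40 °C; then 1 M HCl to pH 4, 0 °C
Reagents that add atoms: lithium hydroxide, [Li+].[OH-]
Why: Saponification of the methyl ester, in which the tertiary triethylsilyl ether is stable to base and to a cold, brief acidification, and no stereocentre is α to the carbonyl so nothing can epimerise.

**Step 9**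
Reactants: 15 2-[(1S,2S)-2,6,6-trimethyl-2-(triethylsilyloxy)cyclohexyl]acetic acid
Product: 16 triethyl{[(1S,2S)-2-(iodomethyl)-1,3,3-trimethylcyclohexyl]oxy}silane
Conditions: PhI(OAc)2, I2, ClCH2CH2Cl, visible light, 60 °C
Reagents that add atoms: iodine, II
Why: Hunsdiecker-type iododecarboxylation through a photolabile acyl hypoiodite, in which loss of CO2 leaves a primary radical on the exocyclic CH2 that iodine traps, so the ester carbon is removed and the ring stereocentres, which are not radical sites, stay untouched.

**Step 10**
Reactants: 17 luteolin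
Product: 18 7-(benzyloxy)-2-[3,4-bis(benzyloxy)phenyl]-5-hydroxy-4H-chromen-4-one (7,3',4'-tri-O-benzylluteolin)
Conditions: BnBr (3.3 equiv), K2CO3, DMF, rt
Reagents that add atoms: benzyl bromide, BrCc1ccccc1
Why: Williamson etherification alkylates the 7-, 3'- and 4'-phenols, while the 5-OH, held by a strong hydrogen bond to the C4 carbonyl, should stay free under mild base at room temperature.

**Step 11**
Reactants: 18 7,3',4'-tri-O-benzylluteolin
Product: 19 7-(benzyloxy)-2-[3,4-bis(benzyloxy)phenyl]-5-hydroxy-6-iodo-4H-chromen-4-one
Conditions: BnMe3N+ ICl2− (1.1 equiv), CaCO3, CH2Cl2/MeOH, rt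
Reagents that add atoms: benzyltrimethylammonium dichloroiodate, C[N+](C)(C)Cc1ccccc1.Cl[I-]Cl
Why: Electrophilic aromatic iodination directed by the free 5-phenol, which in 5-hydroxy-7-alkoxyflavones sends iodine to C6 (the only free position ortho to that phenol), whereas 5-O-alkylated flavones react at C8, so the 5-OH is kept free up to this step.

**Step 12**
Reactants: 19 7-(benzyloxy)-2-[3,4-bis(benzyloxy)phenyl]-5-hydroxy-6-iodo-4H-chromen-4-one
Product: 20 5,7-bis(benzyloxy)-2-[3,4-bis(benzyloxy)phenyl]-6-iodo-4H-chromen-4-one
Conditions: BnBr, K2CO3, Bu4NI (cat.), DMF, 70 °C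
Reagents that add atoms: benzyl bromide, BrCc1ccccc1
Why: Williamson etherification under more forcing conditions alkylates the chelated 5-OH, which removes the acidic proton before the organozinc coupling and leaves the aryl iodide untouched.

**Step 13**
Reactants: 16 triethyl{[(1S,2S)-2-(iodomethyl)-1,3,3-trimethylcyclohexyl]oxy}silane; 20 5,7-bis(benzyloxy)-2-[3,4-bis(benzyloxy)phenyl]-6-iodo-4H-chromen-4-one
Product: 22 5,7-bis(benzyloxy)-2-[3,4-bis(benzyloxy)phenyl]-6-{[(1S,2S)-2,6,6-trimethyl-2-(triethylsilyloxy)cyclohexyl]methyl}-4H-chromen-4-one, via alkylzinc iodide 21 (not isolated)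
Conditions: Zn dust (activated), LiCl, THF, 40 °C; then 20, Pd(OAc)2 (5 mol %), SPhos (10 mol %), THF/NMP, 60 °C
Reagents that add atoms: none
Why: Negishi cross-coupling, in which zinc inserts into the primary carbon–iodine bond and the alkylzinc transmetalates to the arylpalladium iodide formed from 20 and zerovalent palladium, the bulky biarylphosphine SPhos promoting oxidative addition and reductive elimination at the di-ortho-substituted position, while the organozinc tolerates the chromone carbonyl and both ether types and the stereocentres are remote from the reacting CH2.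

**Step 14**
Reactants: 22 the silyl-protected coupling product
Product: 23 5,7-bis(benzyloxy)-2-[3,4-bis(benzyloxy)phenyl]-6-{[(1S,2S)-2-hydroxy-2,6,6-trimethylcyclohexyl]methyl}-4H-chromen-4-one
Conditions: HF·pyridine, pyridine, THF, 0 °C → rt
Reagents that add atoms: none
Why: Fluoride-driven cleavage of the silyl ether under pyridine-buffered conditions, mild enough to avoid ionisation of the tertiary alcohol or its cyclisation onto a flanking oxygen substituent.

**Step 15**
Reactants: 23 the tetra-O-benzyl tertiary alcohol
Product: 24 2-(3,4-dihydroxyphenyl)-5,7-dihydroxy-6-{[(1S,2S)-2-hydroxy-2,6,6-trimethylcyclohexyl]methyl}-4H-chromen-4-one (CNP0257603.1)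
Conditions: H2 (1 atm), Pd/C, THF/MeOH, rt
Reagents that add atoms: none
Why: Catalytic hydrogenolysis removes the four benzyl ethers under neutral conditions, which avoids acid-induced dehydration or ether formation at the tertiary alcohol and, if stopped at full debenzylation, should leave the chromone C2–C3 double bond intact.

**Compound list**

1 | 2-(3-chloropropyl)-2-methyl-1,3-dioxolane | CC1(CCCCl)OCCO1 | starting material
2 | 2-(3-iodopropyl)-2-methyl-1,3-dioxolane | CC1(CCCI)OCCO1 | intermediate
3 | isobutyronitrile (2-methylpropanenitrile) | CC(C)C#N | starting material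
4 | lithiated isobutyronitrile (2-lithio-2-methylpropanenitrile) | [Li+].C[C-](C)C#N | intermediate
5 | 2,2-dimethyl-5-(2-methyl-1,3-dioxolan-2-yl)pentanenitrile | CC1(CCCC(C)(C)C#N)OCCO1 | intermediate
6 | N-(diisobutylaluminio) aldimine of 2,2-dimethyl-5-(2-methyl-1,3-dioxolan-2-yl)pentanal | CC1(CCCC(C)(C)C=N[Al](CC(C)C)CC(C)C)OCCO1 | intermediate
7 | 2,2-dimethyl-5-(2-methyl-1,3-dioxolan-2-yl)pentanal | CC1(CCCC(C)(C)C=O)OCCO1 | intermediate
8 | trimethyl phosphonoacetate | COC(=O)CP(=O)(OC)OC | starting material
9 | sodium salt of trimethyl phosphonoacetate (phosphonate carbanion) | [Na+].COC(=O)[CH-]P(=O)(OC)OC | intermediate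
10 | methyl (E)-4,4-dimethyl-7-(2-methyl-1,3-dioxolan-2-yl)hept-2-enoate | CC1(CCCC(C)(C)/C=C/C(=O)OC)OCCO1 | intermediate
11 | methyl (E)-4,4-dimethyl-8-oxonon-2-enoate | CC(=O)CCCC(C)(C)/C=C/C(=O)OC | intermediate
12 | methyl 2-[(1S,2S)-2-hydroxy-2,6,6-trimethylcyclohexyl]acetate (hydroxyl trans to the CH2CO2Me arm) | CC1(C)CCC[C@](C)(O)[C@H]1CC(=O)OC | intermediate
13 | methyl 2-[(1S,2S)-2,6,6-trimethyl-2-(triethylsilyloxy)cyclohexyl]acetate | CC1(C)CCC[C@](C)(O[Si](CC)(CC)CC)[C@H]1CC(=O)OC | intermediate
14 | lithium 2-[(1S,2S)-2,6,6-trimethyl-2-(triethylsilyloxy)cyclohexyl]acetate | CC1(C)CCC[C@](C)(O[Si](CC)(CC)CC)[C@H]1CC(=O)[O-].[Li+] | intermediate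
15 | 2-[(1S,2S)-2,6,6-trimethyl-2-(triethylsilyloxy)cyclohexyl]acetic acid | CC1(C)CCC[C@](C)(O[Si](CC)(CC)CC)[C@H]1CC(=O)O | intermediate
16 | triethyl{[(1S,2S)-2-(iodomethyl)-1,3,3-trimethylcyclohexyl]oxy}silane | CC1(C)CCC[C@](C)(O[Si](CC)(CC)CC)[C@H]1CI | intermediate
17 | luteolin | O=c1cc(-c2ccc(O)c(O)c2)oc2cc(O)cc(O)c12 | starting material
18 | 7-(benzyloxy)-2-[3,4-bis(benzyloxy)phenyl]-5-hydroxy-4H-chromen-4-one | O=c1cc(-c2ccc(OCc3ccccc3)c(OCc3ccccc3)c2)oc2cc(OCc3ccccc3)cc(O)c12 | intermediate
19 | 7-(benzyloxy)-2-[3,4-bis(benzyloxy)phenyl]-5-hydroxy-6-iodo-4H-chromen-4-one | O=c1cc(-c2ccc(OCc3ccccc3)c(OCc3ccccc3)c2)oc2cc(OCc3ccccc3)c(I)c(O)c12 | intermediate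
20 | 5,7-bis(benzyloxy)-2-[3,4-bis(benzyloxy)phenyl]-6-iodo-4H-chromen-4-one | O=c1cc(-c2ccc(OCc3ccccc3)c(OCc3ccccc3)c2)oc2cc(OCc3ccccc3)c(I)c(OCc3ccccc3)c12 | intermediate
21 | {[(1S,2S)-2,6,6-trimethyl-2-(triethylsilyloxy)cyclohexyl]methyl}zinc iodide | CC1(C)CCC[C@](C)(O[Si](CC)(CC)CC)[C@H]1C[Zn]I | intermediate
22 | 5,7-bis(benzyloxy)-2-[3,4-bis(benzyloxy)phenyl]-6-{[(1S,2S)-2,6,6-trimethyl-2-(triethylsilyloxy)cyclohexyl]methyl}-4H-chromen-4-one | CC1(C)CCC[C@](C)(O[Si](CC)(CC)CC)[C@H]1Cc1c(OCc2ccccc2)cc2oc(-c3ccc(OCc4ccccc4)c(OCc4ccccc4)c3)cc(=O)c2c1OCc1ccccc1 | intermediate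
23 | 5,7-bis(benzyloxy)-2-[3,4-bis(benzyloxy)phenyl]-6-{[(1S,2S)-2-hydroxy-2,6,6-trimethylcyclohexyl]methyl}-4H-chromen-4-one | CC1(C)CCC[C@](C)(O)[C@H]1Cc1c(OCc2ccccc2)cc2oc(-c3ccc(OCc4ccccc4)c(OCc4ccccc4)c3)cc(=O)c2c1OCc1ccccc1 | intermediate
24 | 2-(3,4-dihydroxyphenyl)-5,7-dihydroxy-6-{[(1S,2S)-2-hydroxy-2,6,6-trimethylcyclohexyl]methyl}-4H-chromen-4-one | CC1(C)CCC[C@](C)(O)[C@H]1Cc1c(O)cc2oc(-c3ccc(O)c(O)c3)cc(=O)c2c1O | target

**Step count**

Total: 15 steps. Longest linear sequence: 12 steps (steps 1–9 and 13–15); steps 10–12 form the three-step luteolin branch.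

**Steps most likely to fail**

Step 6. The chiral ligand may not remain bound to samarium during C–C bond formation, giving poor facial selectivity. In addition, the trans preference may be eroded because the pseudo-axial methyl at the ketyl carbon meets an axial methyl of the gem-dimethyl group. The fallback sets out from 11 and returns at 12. Keto enoate 11 is cyclised with SmI2 and t-BuOH in THF at −78 °C without the chiral ligand, which is the known diastereoselective ketone–enoate cyclisation. After chromatographic removal of any cis-lactone this should give racemic methyl 2-(trans-2-hydroxy-2,6,6-trimethylcyclohexyl)acetate F1. F1 is then resolved by preparative chromatography on a polysaccharide chiral stationary phase (supercritical CO2/MeOH). The (1S,2S) enantiomer is 12, and its configuration is to be assigned by anomalous-dispersion X-ray analysis of a crystalline derivative.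

Step 13. Transmetalation of the β-branched alkylzinc and reductive elimination at the di-ortho-alkoxy arylpalladium may be slow, so that protodezincation and reduction of the aryl iodide take over. The fallback sets out from 15 and returns at 22, bypassing steps 9 and 13. Acid 15 is condensed with N-hydroxyphthalimide using N,N'-diisopropylcarbodiimide and catalytic DMAP in CH2Cl2 to give the redox-active ester 1,3-dioxoisoindolin-2-yl 2-[(1S,2S)-2,6,6-trimethyl-2-(triethylsilyloxy)cyclohexyl]acetate F2. F2 is coupled with aryl iodide 20 under NiBr2·glyme, 4,4'-di-tert-butyl-2,2'-bipyridine and Zn in DMA at room temperature (known nickel-catalysed reductive decarboxylative arylation). Here the primary radical released on decarboxylation is captured at an arylnickel species, so no transmetalation to palladium is required.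

Step 7. Intramolecular acyl transfer of the γ-hydroxy ester to the trans-fused γ-lactone may compete with silylation of the hindered tertiary alcohol, or may already occur during work-up of step 6. The fallback sets out from 12 and returns at 15, bypassing steps 7 and 8. Hydroxy ester 12, together with any lactone formed from it, is opened with KOH in aqueous MeOH at 50 °C to potassium 2-[(1S,2S)-2-hydroxy-2,6,6-trimethylcyclohexyl]acetate F3, which is dried azeotropically. Both oxygens are silylated with excess Et3SiOTf and 2,6-lutidine in CH2Cl2 to give triethylsilyl 2-[(1S,2S)-2,6,6-trimethyl-2-(triethylsilyloxy)cyclohexyl]acetate F4. The labile silyl ester is then hydrolysed selectively with K2CO3 (cat.) in aqueous MeOH at 0 °C to give acid 15. Protection is thus applied after the ester has been opened instead of before its hydrolysis.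

**Further compounds**

F1 | step 6 | racemic methyl 2-(trans-2-hydroxy-2,6,6-trimethylcyclohexyl)acetate (1:1 mixture of 12 and its enantiomer) | CC1(C)CCC[C@](C)(O)[C@H]1CC(=O)OC.CC1(C)CCC[C@@](C)(O)[C@@H]1CC(=O)OC
F2 | step 13 | 1,3-dioxoisoindolin-2-yl 2-[(1S,2S)-2,6,6-trimethyl-2-(triethylsilyloxy)cyclohexyl]acetate | CC1(C)CCC[C@](C)(O[Si](CC)(CC)CC)[C@H]1CC(=O)ON1C(=O)c2ccccc2C1=O
F3 | step 7 | potassium 2-[(1S,2S)-2-hydroxy-2,6,6-trimethylcyclohexyl]acetate | CC1(C)CCC[C@](C)(O)[C@H]1CC(=O)[O-].[K+]
F4 | step 7 | triethylsilyl 2-[(1S,2S)-2,6,6-trimethyl-2-(triethylsilyloxy)cyclohexyl]acetate | CC1(C)CCC[C@](C)(O[Si](CC)(CC)CC)[C@H]1CC(=O)O[Si](CC)(CC)CC
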